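## Analysis of the target

The target is a flavanone: a benzene ring A fused to a 2,3-dihydropyran-4-one ring C (O1, C2, C3, C4=O, C4a, C8a), with ring B, a 3-hydroxy-4-methoxyphenyl group, on C2. Ring A is substituted everywhere except C6: methoxy groups on C5 and C7, a 3-methylbut-2-enyl (prenyl) group on C8, the ketone carbon on C4a and the ring oxygen on C8a. C2 is the only stereocentre and is (S). It is benzylic, bonded to O1 and β to the ketone, so it is lost by retro-oxa-Michael opening to the 2'-hydroxychalcone under base and by benzylic ionisation under strong acid. The sensitive groups are the trisubstituted alkene of the prenyl group, the single free phenol on ring B (to be told apart from three methyl ethers) and the electron-rich ring A. The difficulty is twofold: placing the prenyl group on C8 rather than on the near-equivalent C6 of a phloroglucinol core, and setting C2 so that it survives to the end. The plan rests on one feature: C5, C6, C7 and C8 with their substituents (OMe, H, OMe, prenyl) are the four carbons of a 4-substituted 1,1,3-trioxygenated butadiene, while C4a and C8a are the α- and β-carbons of the enone of a 2-aryl-2,3-dihydropyran-4-one, which is ring C with C2 already in place. Ring A can therefore be built last, by cycloaddition and aromatisation, onto a ring C made in enantioenriched form by a catalytic hetero-Diels–Alder reaction.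

## Retrosynthetic reasoning

**19 ⇒ 18.** The last operation touches no skeletal bond: the ring B phenol is released from its tert-butyldimethylsilyl ether 18. The phenol has to be masked because the route passes through a Lewis-acid-catalysed aldehyde addition, an electrophilic bromination and silyl ketene acetal chemistry. A silyl ether is chosen because buffered fluoride removes it without base strong enough to open ring C and without acid that would touch the prenyl group.

**18 ⇒ 7 + 15.** Ring A is cut at C4a–C5 and C8–C8a. This gives the brominated dihydropyranone 7 (ring C with C2, ring B and the two future ring-fusion carbons) and the triene 15, whose diene part carries both methoxy oxygens and the prenyl group. Cutting here makes the substitution pattern of ring A a consequence of how the fragments are joined, so no regioselective substitution on a phloroglucinol is needed, and the route is convergent. The forward reaction has three tasks: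
- Regiochemistry: the prenyl-bearing diene terminus must bond to the enone β-carbon and the ketene acetal carbon to the brominated α-carbon.
- Aromatisation: the adduct must lose the silyloxy group (not the methoxy group) from C5 together with H8, and HBr across C4a–C8a.
- C2 must be left alone.

Bromine and H8a are cis in the adduct and H8a is not α to a carbonyl, so a base-induced anti elimination of HBr is not possible at that stage. The silyloxy group is therefore expelled first, and HBr is lost afterwards from the resulting cyclohexadiene, where the elimination is aromatising and needs no anti-periplanar hydrogen.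

**7 ⇒ 5.** The C5–Br bond of the pyranone is cut. Bromine is put on the α-carbon of the enone 5 because it lowers the LUMO of a weak (vinylogous ester) dienophile and supplies the oxidation level that turns a cyclohexene into a benzene. The forward reaction is an addition–elimination α-bromination that must prefer the enol ether double bond to ring B.

**5 ⇒ 2 + 3.** Ring C is cut at C2–C3 and O1–C6 (pyranone numbering), giving aldehyde 2 and Danishefsky's diene 3. This is the place to set C2: the catalytic asymmetric hetero-Diels–Alder reaction of aromatic aldehydes is established, and the stereocentre is then carried through steps that do not enolise towards it under basic conditions.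

**2 ⇒ 1.** The silyl ether is cut back to isovanillin 1, which has the ring B oxygen pattern with the right oxygen free.

**15 ⇒ 13 ⇒ 11 ⇒ 8 + 9.** The O–Si bond of 15 is cut to give the β-methoxy enoate 13 (γ-deprotonation and O-silylation in the forward sense). The enol ether of 13 goes back to the β-keto ester 11. The C4–C5 bond of 11 is cut to methyl acetoacetate 8 and prenyl bromide 9 (dianion γ-alkylation). The prenyl group is thus attached to the carbon that becomes C8 before ring A exists.

## Alternatives that were turned down

**Alternative 1:** The disconnection is O1–C8a.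
- Forward key step: an open-chain precursor, (1S,3S)-1-[2-bromo-4,6-dimethoxy-3-(3-methylbut-2-en-1-yl)phenyl]-3-[4-methoxy-3-(methoxymethoxy)phenyl]propane-1,3-diol A2, is cyclised by copper-catalysed intramolecular O-arylation (CuI, a diamine or phenanthroline ligand, carbonate base). The product is the flavan-4-ol A1, which still needs oxidation at C4 and acidic removal of the methoxymethyl group.
- For: every reaction type is known. The C2–O bond is never broken, so the configuration made in an open-chain asymmetric aldol or reduction is kept with certainty. On these two points it is stronger than the chosen route.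
- Against: A2 needs ring A as a hexasubstituted aryl bromide, made by classical substitution on a phloroglucinol ether with the C6/C8 ambiguity. The bromide is flanked by the prenyl group and the side chain and sits on an electron-rich ring, both of which slow the copper step. C4 must be carried as a carbinol, because a β-hydroxy ketone would eliminate to the chalcone under the basic coupling, so oxidation and deprotection steps follow, the latter in acid in the presence of the prenyl group.
- Comparison: the sequence is clearly longer than eight steps. The chosen route offers ring A with its substituents fixed by construction and a five-step longest linear sequence, at the price of an untested key step.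

**Alternative 2:** The disconnection is O1–C2 and C3–C4.
- Forward key step: 2-hydroxy-4,6-dimethoxy-3-(3-methylbut-2-en-1-yl)benzaldehyde A4 and an orthoformate give, under a chiral Brønsted acid, a 4-methoxy ortho-quinone methide. This adds to the styrene tert-butyl(5-ethenyl-2-methoxyphenoxy)dimethylsilane A5 to give the 4-methoxyflavan A3.
- For: it is at least as convergent as the chosen route, forms ring C and the C2 stereocentre in one step, and the para-methoxystyrene is a well-matched electron-rich partner.
- Against: A3 is at the flavan oxidation level, so the benzylic methyl ether has to be converted into the ketone in further steps with oxidants that also threaten the prenyl group and ring A. A4 is an ortho-prenylphenol, which cyclises to a 2,2-dimethylchroman under Brønsted acid. The cation from a 2,4-dimethoxy-substituted quinone methide is so stabilised that tight ion pairing with a chiral anion, and hence enantiocontrol, is doubtful, and A5 tends to polymerise in acid. A4 again requires regioselective synthesis of the ring A pattern.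
- Comparison: the chosen route gives the ketone oxidation level directly, never exposes a free phenol next to the prenyl group, and sets C2 by an established catalytic reaction.

**Alternative 3:** The disconnection is C3=C4.
- Forward key step: (S)-tert-butyl[5-(1-{2-[1-(tert-butyldimethylsilyloxy)ethenyl]-3,5-dimethoxy-6-(3-methylbut-2-en-1-yl)phenoxy}prop-2-en-1-yl)-2-methoxyphenoxy]dimethylsilane A7 undergoes ring-closing metathesis with second-generation Grubbs catalyst between the vinyl group on C2 and the silyl enol ether on C4a. The product is the 4-silyloxy-2H-chromene A6.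
- For: the endgame is as good as or better than the chosen one, since fluoride would unmask ketone and phenol of A6 together.
- Against: the prenyl group is a third olefin ortho to the ether oxygen. The ruthenium carbene formed at the vinyl group can close onto it to a seven-membered ring with loss of isobutene, while the 1,1-disubstituted silyl enol ether is the poorer metathesis partner. The C2 centre of A7 and A6 is allylic, benzylic and an aryl ether at once, so it is exposed to ionisation and to ruthenium hydride double-bond migration. Making A7 enantioselectively means an asymmetric allylic etherification of a di-ortho-substituted phenol, after ring A has been assembled by classical means.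
- Comparison: the step count is higher. The chosen route has no competing olefin problem and a less exposed stereocentre.

Key step: step 7

## Assumptions

- (S)-BINOL is written on the assumption that the BINOL–titanium catalyst delivers the diene to the Si face of the aldehyde, as it does in allyl additions with the same catalyst. If the sense proves opposite, (R)-BINOL is used and nothing else changes.
- The geometry at C1=C2 of 14 and 15 is drawn with the lithium-oxy or silyloxy group cis to C3. It has no bearing on the outcome because both oxygen substituents sit on C1.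

## Route

Step 1
Reactants: 1 isovanillin (3-hydroxy-4-methoxybenzaldehyde)
Product: 2 3-(tert-butyldimethylsilyloxy)-4-methoxybenzaldehyde
Conditions: t-BuMe2SiCl, imidazole, DMF, rt
Reagents that add atoms: tert-butyldimethylsilyl chloride, CC(C)(C)[Si](C)(C)Cl
Why: Imidazole-promoted O-silylation of a phenol. The aryl silyl ether masks the phenol against the Lewis acid, bromine and silyl ketene acetal chemistry that follow and is removable by fluoride at the end.

Step 2
Reactants: 2 3-(tert-butyldimethylsilyloxy)-4-methoxybenzaldehyde; 3 trans-1-methoxy-3-(trimethylsilyloxy)buta-1,3-diene (Danishefsky's diene)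
Product: 5 (2S)-2-[3-(tert-butyldimethylsilyloxy)-4-methoxyphenyl]-2,3-dihydro-4H-pyran-4-one, via silylated Mukaiyama aldol adduct 4 (not isolated)
Conditions: Ti(OiPr)4 (10 mol %), (S)-BINOL (20 mol %), 4 Å MS, Et2O, −20 °C; then CF3CO2H, CH2Cl2, 0 °C
Reagents that add atoms: none
Why: Catalytic asymmetric hetero-Diels–Alder reaction in its stepwise Mukaiyama aldol form: the BINOL–titanium complex binds the aldehyde and the diene terminus adds to its Si face, which sets C2 as (S). Trifluoroacetic acid then closes 4 by conjugate addition of the carbinol oxygen and loss of methanol.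

Step 3
Reactants: 5 (2S)-2-[3-(tert-butyldimethylsilyloxy)-4-methoxyphenyl]-2,3-dihydro-4H-pyran-4-one
Product: 7 (2S)-5-bromo-2-[3-(tert-butyldimethylsilyloxy)-4-methoxyphenyl]-2,3-dihydro-4H-pyran-4-one, via 5,6-dibromide 6 (not isolated)
Conditions: Br2 (1.05 equiv), CH2Cl2, −78 °C; then Et3N, −78 → 0 °C
Reagents that add atoms: bromine, BrBr
Why: α-Halogenation of an enone by addition–elimination: at −78 °C bromine adds to the enol ether C5=C6 bond much faster than it substitutes ring B, and triethylamine removes the acidic H5 of 6 with loss of the anomeric bromide. C2 is not involved.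

Step 4
Reactants: 8 methyl acetoacetate; 9 prenyl bromide (1-bromo-3-methylbut-2-ene)
Product: 11 methyl 7-methyl-3-oxooct-6-enoate, via acetoacetate dianion 10 (not isolated)
Conditions: NaH, THF, 0 °C; n-BuLi, 0 °C; then 9, 0 °C → rt; aq. HCl
Reagents that add atoms: none
Why: γ-Alkylation of a β-keto ester dianion: the more basic terminal carbanion of 10 displaces the allylic bromide in an SN2 reaction, so only C4 is alkylated.

Step 5
Reactants: 11 methyl 7-methyl-3-oxooct-6-enoate
Product: 13 methyl (2E)-3-methoxy-7-methylocta-2,6-dienoate, via dimethyl ketal 12 (not isolated)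
Conditions: HC(OMe)3, MeOH, TsOH (cat.), rt; then PPTS (cat.), toluene, 110 °C, −MeOH
Reagents that add atoms: trimethyl orthoformate, COC(OC)OC; methanol, CO
Why: Acid-catalysed ketalisation with the orthoformate as water scavenger, then elimination of methanol to the conjugated enol ether, the (E) isomer being the thermodynamic product. The isolated trisubstituted alkene is inert to catalytic sulfonic acid under anhydrous conditions.

Step 6
Reactants: 13 methyl (2E)-3-methoxy-7-methylocta-2,6-dienoate
Product: 15 (1Z,3Z)-1,3-dimethoxy-7-methyl-1-(trimethylsilyloxy)octa-1,3,6-triene, via lithium dienolate 14 (not isolated)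
Conditions: LiN(iPr)2 (LDA), THF, −78 °C; Me3SiCl, −78 °C → rt; pentane, filtration under Ar, used crude
Reagents that add atoms: chlorotrimethylsilane, C[Si](C)(C)Cl
Why: Kinetic γ-deprotonation of the β-methoxy enoate (the C4 methylene is cis to the ester) and O-silylation of the extended enolate give the vinylogous silyl ketene acetal. Allylic strain in 14 should place the C5 chain trans to C2 across C3=C4, the geometry that allows the s-cis diene.

Step 7
Reactants: 7 (2S)-5-bromo-2-[3-(tert-butyldimethylsilyloxy)-4-methoxyphenyl]-2,3-dihydro-4H-pyran-4-one; 15 (1Z,3Z)-1,3-dimethoxy-7-methyl-1-(trimethylsilyloxy)octa-1,3,6-triene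
Product: 18 (2S)-2-[3-(tert-butyldimethylsilyloxy)-4-methoxyphenyl]-5,7-dimethoxy-8-(3-methylbut-2-en-1-yl)-2,3-dihydro-4H-chromen-4-one, via bromo ketal cycloadduct 16 (not isolated), via bromo dihydroarene 17 (not isolated)
Conditions: 15 (2.5 equiv), toluene, 85 °C, sealed; evaporate (high vacuum, removes surplus 15); Me3SiOTf (1.1 equiv), 2,6-di-tert-butyl-4-methylpyridine, CH2Cl2, −78 °C; then Et3N, −78 °C → rt
Reagents that add atoms: none
Why: Proposed new method: A 1,1,3-trioxygenated diene has not been added to a 5-halo-2,3-dihydropyran-4-one, but the step joins two known reaction types, the Diels–Alder/aromatisation of Brassard-type dienes with halo-quinones and the Diels–Alder reactions of 3-substituted chromones and 5-substituted dihydropyranones as dienophiles. A strongly polarised, asynchronous [4+2] addition (possibly a stepwise Mukaiyama–Michael addition followed by ring closure) is expected, in which ring A is closed as a six-membered carbocycle by the two new bonds C8–C8a and C4a–C5, giving 16 with bromine and H8a cis. Regiochemistry, the one selectivity that matters, follows from matched polarity: the prenyl-bearing diene terminus has the largest HOMO coefficient and bonds to the enone β-carbon, so the ketene acetal carbon ends on the brominated α-carbon and its methoxy group peri to the ketone, while bromine lowers the LUMO of the vinylogous ester and supplies the oxidation level. Because H8a is cis to bromine and not α to a carbonyl, the base-induced loss of hydrogen halide that follows halo-quinone cycloadditions is not available in 16, so the two eliminations are taken in the other order. Me3SiOTf silylates the silyloxy oxygen of the mixed methyl silyl ketal, which leaves as hexamethyldisiloxane in preference to methoxide as in Lewis-acid reactions of O-silyl O-alkyl acetals, and the 1,3-dimethoxyallyl cation loses H8 to the hindered pyridine to give diene 17 with the C5 methoxy group in place. In 17 the bromide is tertiary and doubly allylic, so its loss gives the arenium ion of 18 protonated at C8a and Et3N takes that proton (or effects a syn elimination); no anti-periplanar arrangement is needed and the benzene ring forms irreversibly. All four new sp3 centres (C4a, C5, C8, C8a) are destroyed again, so endo/exo and facial selectivity are immaterial and no stereocentre is created, and C2 is remote from the reacting enone and sees only a tertiary amine at or below room temperature.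

Step 8
Reactants: 18 (2S)-2-[3-(tert-butyldimethylsilyloxy)-4-methoxyphenyl]-5,7-dimethoxy-8-(3-methylbut-2-en-1-yl)-2,3-dihydro-4H-chromen-4-one
Product: 19 (2S)-2-(3-hydroxy-4-methoxyphenyl)-5,7-dimethoxy-8-(3-methylbut-2-en-1-yl)-2,3-dihydro-4H-chromen-4-one (CNP0403319.1)
Conditions: Bu4NF, AcOH (1:1), THF, 0 °C
Reagents that add atoms: none
Why: Fluoride cleaves the aryl O–Si bond. Buffering with acetic acid keeps the medium non-basic, so ring C should not open by retro-oxa-Michael reaction and C2 should keep its configuration; the methyl ethers and the prenyl group are inert.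

## Compound list

1 | isovanillin (3-hydroxy-4-methoxybenzaldehyde) | O=Cc1ccc(OC)c(O)c1 | starting material
2 | 3-(tert-butyldimethylsilyloxy)-4-methoxybenzaldehyde | O=Cc1ccc(OC)c(O[Si](C)(C)C(C)(C)C)c1 | intermediate
3 | trans-1-methoxy-3-(trimethylsilyloxy)buta-1,3-diene (Danishefsky's diene) | CO/C=C/C(=C)O[Si](C)(C)C | starting material
4 | (1E,5S)-5-[3-(tert-butyldimethylsilyloxy)-4-methoxyphenyl]-1-methoxy-5-(trimethylsilyloxy)pent-1-en-3-one | CO/C=C/C(=O)C[C@H](O[Si](C)(C)C)c1ccc(OC)c(O[Si](C)(C)C(C)(C)C)c1 | intermediate (not isolated)
5 | (2S)-2-[3-(tert-butyldimethylsilyloxy)-4-methoxyphenyl]-2,3-dihydro-4H-pyran-4-one | COc1ccc([C@@H]2CC(=O)C=CO2)cc1O[Si](C)(C)C(C)(C)C | intermediate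
6 | (2S)-5,6-dibromo-2-[3-(tert-butyldimethylsilyloxy)-4-methoxyphenyl]tetrahydro-4H-pyran-4-one (numbered as in 5; mixture of diastereomers at C5 and C6) | COc1ccc([C@@H]2CC(=O)C(Br)C(Br)O2)cc1O[Si](C)(C)C(C)(C)C | intermediate (not isolated)
7 | (2S)-5-bromo-2-[3-(tert-butyldimethylsilyloxy)-4-methoxyphenyl]-2,3-dihydro-4H-pyran-4-one | COc1ccc([C@@H]2CC(=O)C(Br)=CO2)cc1O[Si](C)(C)C(C)(C)C | intermediate
8 | methyl acetoacetate | COC(=O)CC(C)=O | starting material
9 | prenyl bromide (1-bromo-3-methylbut-2-ene) | CC(C)=CCBr | starting material
10 | sodium lithium dianion of methyl acetoacetate | [CH2-]C(=O)[CH-]C(=O)OC.[Na+].[Li+] | intermediate (not isolated)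
11 | methyl 7-methyl-3-oxooct-6-enoate | COC(=O)CC(=O)CCC=C(C)C | intermediate
12 | methyl 3,3-dimethoxy-7-methyloct-6-enoate | COC(=O)CC(OC)(OC)CCC=C(C)C | intermediate (not isolated)
13 | methyl (2E)-3-methoxy-7-methylocta-2,6-dienoate | COC(=O)/C=C(/OC)CCC=C(C)C | intermediate
14 | lithium dienolate of 13 (lithium 1,3-dimethoxy-7-methylocta-1,3,6-trien-1-olate; O–Li cis to C3, C5 chain trans to C2) | [Li+].CO/C([O-])=C/C(OC)=C/CC=C(C)C | intermediate (not isolated)
15 | (1Z,3Z)-1,3-dimethoxy-7-methyl-1-(trimethylsilyloxy)octa-1,3,6-triene | CO/C(O[Si](C)(C)C)=C/C(OC)=C/CC=C(C)C | intermediate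
16 | (2S)-4a-bromo-2-[3-(tert-butyldimethylsilyloxy)-4-methoxyphenyl]-5,7-dimethoxy-8-(3-methylbut-2-en-1-yl)-5-(trimethylsilyloxy)-2,3,4a,5,8,8a-hexahydro-4H-chromen-4-one (cis ring fusion; mixture of diastereomers at C4a, C5, C8, C8a) | COc1ccc([C@@H]2CC(=O)C3(Br)C(OC)(O[Si](C)(C)C)C=C(OC)C(CC=C(C)C)C3O2)cc1O[Si](C)(C)C(C)(C)C | intermediate (not isolated)
17 | (2S)-4a-bromo-2-[3-(tert-butyldimethylsilyloxy)-4-methoxyphenyl]-5,7-dimethoxy-8-(3-methylbut-2-en-1-yl)-2,3,4a,8a-tetrahydro-4H-chromen-4-one (mixture at C4a/C8a) | COc1ccc([C@@H]2CC(=O)C3(Br)C(OC)=CC(OC)=C(CC=C(C)C)C3O2)cc1O[Si](C)(C)C(C)(C)C | intermediate (not isolated)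
18 | (2S)-2-[3-(tert-butyldimethylsilyloxy)-4-methoxyphenyl]-5,7-dimethoxy-8-(3-methylbut-2-en-1-yl)-2,3-dihydro-4H-chromen-4-one | COc1ccc([C@@H]2CC(=O)c3c(OC)cc(OC)c(CC=C(C)C)c3O2)cc1O[Si](C)(C)C(C)(C)C | intermediate
19 | (2S)-2-(3-hydroxy-4-methoxyphenyl)-5,7-dimethoxy-8-(3-methylbut-2-en-1-yl)-2,3-dihydro-4H-chromen-4-one (CNP0403319.1) | COc1ccc([C@@H]2CC(=O)c3c(OC)cc(OC)c(CC=C(C)C)c3O2)cc1O | target

## Step count and risks

Total step count: 8. Longest linear sequence: 5 steps (1 → 2 → 5 → 7 → 18 → 19, and equally 8 → 11 → 13 → 15 → 18 → 19).

**Step 7 (key step, proposed new method).**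
- What may go wrong: the vinylogous-ester enone is a weak dienophile, so the union may stop at the open-chain conjugate addition stage, or not start below the temperature at which the diene decomposes. In the aromatisation, the mixed ketal may ionise with loss of methanol instead of the silyloxy group, which would leave a free C5 phenol after work-up. The Lewis acid may also open ring C by benzylic ionisation or by bromophilic attack on the α-bromo ketone, with erosion of the C2 configuration.
- Fallback (known chemistry): the benzannulation is given up and ring B is joined to a preformed chromone by catalytic asymmetric conjugate addition of an arylboronic acid. It sets out from 9. Commercial 2'-hydroxy-4',6'-dimethoxyacetophenone is C-prenylated ortho to the phenoxide with 9 (sodium phenoxide in toluene) to give 1-[2-hydroxy-4,6-dimethoxy-3-(3-methylbut-2-en-1-yl)phenyl]ethan-1-one F1. Condensation with N,N-dimethylformamide dimethyl acetal gives (2E)-3-(dimethylamino)-1-[2-hydroxy-4,6-dimethoxy-3-(3-methylbut-2-en-1-yl)phenyl]prop-2-en-1-one F2, which closes in warm acetic acid to 5,7-dimethoxy-8-(3-methylbut-2-en-1-yl)-4H-chromen-4-one F3. Commercial 5-bromo-2-methoxyphenol is silylated to (5-bromo-2-methoxyphenoxy)(tert-butyl)dimethylsilane F4 and converted by bromine–lithium exchange and borylation with triisopropyl borate into [3-(tert-butyldimethylsilyloxy)-4-methoxyphenyl]boronic acid F5. Addition of F5 to F3 with Pd(OCOCF3)2 and the antipode of 4-tert-butyl-2-(pyridin-2-yl)-4,5-dihydrooxazole that gives the (2S) product (NH4PF6, water, 1,2-dichloroethane, 60 °C) comes back to the route at 18.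

**Step 2.**
- What may go wrong: the electron-rich, meta-silyloxy-substituted aldehyde binds the titanium catalyst weakly, so the uncatalysed background addition may lower the enantiomeric purity, and the facial sense rests on analogy.
- Fallback: a stoichiometric chiral boron aldol replaces the catalytic reaction. It sets out from 2. The boron enolate of (E)-4-chlorobut-3-en-2-one, made with the appropriate antipode of chlorodiisopinocampheylborane and iPr2NEt, adds to 2 to give, after oxidative work-up, (1E,5S)-5-[3-(tert-butyldimethylsilyloxy)-4-methoxyphenyl]-1-chloro-5-hydroxypent-1-en-3-one F6. Me3SiOTf (cat.) and iPr2NEt close F6 by oxa-conjugate addition and loss of chloride, and the route is rejoined at 5.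

**Step 3.**
- What may go wrong: electrophilic bromination of ring B (activated by the methoxy and silyloxy groups), or over-bromination, may compete with addition to the enol ether.
- Fallback: the halogen is introduced by iodine–pyridine α-iodination, which does not halogenate dialkoxyarenes, and the iodide is carried into the key step. It sets out from 5. I2 and pyridine in CH2Cl2 give (2S)-2-[3-(tert-butyldimethylsilyloxy)-4-methoxyphenyl]-5-iodo-2,3-dihydro-4H-pyran-4-one F7. F7 takes the place of 7 in step 7 and passes through the 4a-iodo analogue of 16, F8, and the 4a-iodo analogue of 17, F9, which loses hydrogen iodide. The route is rejoined at 18.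

**Step 6.**
- What may go wrong: the trimethylsilyl ketene acetal may hydrolyse during isolation, and a mixture of C3=C4 isomers may form, of which only the one with the chain trans to C2 can reach the s-cis conformation. Neither can be corrected on a crude, unpurifiable diene.
- Fallback: a purifiable diene is carried instead, so that its isomer ratio can be measured and improved before the key step. It sets out from 14. The dienolate is trapped with t-BuMe2SiCl in THF/DMPU to give (1Z,3Z)-1-(tert-butyldimethylsilyloxy)-1,3-dimethoxy-7-methylocta-1,3,6-triene F10, which tolerates distillation or chromatography on deactivated silica. F10 replaces 15 in step 7; its cycloadduct, the 5-(tert-butyldimethylsilyloxy) analogue of 16, F11, loses the silyloxy group with Me3SiOTf in the same way, and the route is rejoined at 17.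

## Further compounds

F1 | step 7 | 1-[2-hydroxy-4,6-dimethoxy-3-(3-methylbut-2-en-1-yl)phenyl]ethan-1-one | CC(=O)c1c(OC)cc(OC)c(CC=C(C)C)c1O
F2 | step 7 | (2E)-3-(dimethylamino)-1-[2-hydroxy-4,6-dimethoxy-3-(3-methylbut-2-en-1-yl)phenyl]prop-2-en-1-one | CN(C)/C=C/C(=O)c1c(OC)cc(OC)c(CC=C(C)C)c1O
F3 | step 7 | 5,7-dimethoxy-8-(3-methylbut-2-en-1-yl)-4H-chromen-4-one | O=c1ccoc2c(CC=C(C)C)c(OC)cc(OC)c12
F4 | step 7 | (5-bromo-2-methoxyphenoxy)(tert-butyl)dimethylsilane | COc1ccc(Br)cc1O[Si](C)(C)C(C)(C)C
F5 | step 7 | [3-(tert-butyldimethylsilyloxy)-4-methoxyphenyl]boronic acid | COc1ccc(B(O)O)cc1O[Si](C)(C)C(C)(C)C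
F6 | step 2 | (1E,5S)-5-[3-(tert-butyldimethylsilyloxy)-4-methoxyphenyl]-1-chloro-5-hydroxypent-1-en-3-one | Cl/C=C/C(=O)C[C@H](O)c1ccc(OC)c(O[Si](C)(C)C(C)(C)C)c1
F7 | step 3 | (2S)-2-[3-(tert-butyldimethylsilyloxy)-4-methoxyphenyl]-5-iodo-2,3-dihydro-4H-pyran-4-one | COc1ccc([C@@H]2CC(=O)C(I)=CO2)cc1O[Si](C)(C)C(C)(C)C
F8 | step 3 | (2S)-2-[3-(tert-butyldimethylsilyloxy)-4-methoxyphenyl]-4a-iodo-5,7-dimethoxy-8-(3-methylbut-2-en-1-yl)-5-(trimethylsilyloxy)-2,3,4a,5,8,8a-hexahydro-4H-chromen-4-one (mixture of diastereomers) | COc1ccc([C@@H]2CC(=O)C3(I)C(OC)(O[Si](C)(C)C)C=C(OC)C(CC=C(C)C)C3O2)cc1O[Si](C)(C)C(C)(C)C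
F9 | step 3 | (2S)-2-[3-(tert-butyldimethylsilyloxy)-4-methoxyphenyl]-4a-iodo-5,7-dimethoxy-8-(3-methylbut-2-en-1-yl)-2,3,4a,8a-tetrahydro-4H-chromen-4-one (mixture at C4a/C8a) | COc1ccc([C@@H]2CC(=O)C3(I)C(OC)=CC(OC)=C(CC=C(C)C)C3O2)cc1O[Si](C)(C)C(C)(C)C
F10 | step 6 | (1Z,3Z)-1-(tert-butyldimethylsilyloxy)-1,3-dimethoxy-7-methylocta-1,3,6-triene | CO/C(O[Si](C)(C)C(C)(C)C)=C/C(OC)=C/CC=C(C)C
F11 | step 6 | (2S)-4a-bromo-5-(tert-butyldimethylsilyloxy)-2-[3-(tert-butyldimethylsilyloxy)-4-methoxyphenyl]-5,7-dimethoxy-8-(3-methylbut-2-en-1-yl)-2,3,4a,5,8,8a-hexahydro-4H-chromen-4-one (mixture of diastereomers) | COc1ccc([C@@H]2CC(=O)C3(Br)C(OC)(O[Si](C)(C)C(C)(C)C)C=C(OC)C(CC=C(C)C)C3O2)cc1O[Si](C)(C)C(C)(C)C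
A1 | alternative 1 | (2S,4S)-5,7-dimethoxy-2-[4-methoxy-3-(methoxymethoxy)phenyl]-8-(3-methylbut-2-en-1-yl)chroman-4-ol | COCOc1cc([C@@H]2C[C@H](O)c3c(OC)cc(OC)c(CC=C(C)C)c3O2)ccc1OC
A2 | alternative 1 | (1S,3S)-1-[2-bromo-4,6-dimethoxy-3-(3-methylbut-2-en-1-yl)phenyl]-3-[4-methoxy-3-(methoxymethoxy)phenyl]propane-1,3-diol | COCOc1cc([C@@H](O)C[C@H](O)c2c(OC)cc(OC)c(CC=C(C)C)c2Br)ccc1OC
A3 | alternative 2 | (2S,4S)-2-[3-(tert-butyldimethylsilyloxy)-4-methoxyphenyl]-4,5,7-trimethoxy-8-(3-methylbut-2-en-1-yl)chroman | COc1ccc([C@@H]2C[C@H](OC)c3c(OC)cc(OC)c(CC=C(C)C)c3O2)cc1O[Si](C)(C)C(C)(C)C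
A4 | alternative 2 | 2-hydroxy-4,6-dimethoxy-3-(3-methylbut-2-en-1-yl)benzaldehyde | O=Cc1c(OC)cc(OC)c(CC=C(C)C)c1O
A5 | alternative 2 | tert-butyl(5-ethenyl-2-methoxyphenoxy)dimethylsilane | C=Cc1ccc(OC)c(O[Si](C)(C)C(C)(C)C)c1
A6 | alternative 3 | (2S)-4-(tert-butyldimethylsilyloxy)-2-[3-(tert-butyldimethylsilyloxy)-4-methoxyphenyl]-5,7-dimethoxy-8-(3-methylbut-2-en-1-yl)-2H-chromene | COc1ccc([C@@H]2C=C(O[Si](C)(C)C(C)(C)C)c3c(OC)cc(OC)c(CC=C(C)C)c3O2)cc1O[Si](C)(C)C(C)(C)C
A7 | alternative 3 | (S)-tert-butyl[5-(1-{2-[1-(tert-butyldimethylsilyloxy)ethenyl]-3,5-dimethoxy-6-(3-methylbut-2-en-1-yl)phenoxy}prop-2-en-1-yl)-2-methoxyphenoxy]dimethylsilane | COc1ccc([C@H](C=C)Oc2c(CC=C(C)C)c(OC)cc(OC)c2C(=C)O[Si](C)(C)C(C)(C)C)cc1O[Si](C)(C)C(C)(C)C
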